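A direct plan would build the arylnaphthoic acid first and attach the lactate last: an aryl Grignard reagent would be acylated with succinic anhydride to the γ-keto acid A1, a Perkin-type condensation with the protected aldehyde would give the arylidene butenolide A2, and acid methanolysis with cyclodehydration at C4–C4a, then saponification, would give the tetra-O-benzyl naphthoic acid A3.
Carbodiimide esterification of A3 with the benzyl-protected (R)-danshensu A4 would give the hepta-benzyl ester A5, and hydrogenolysis of A5 would finish.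
Its weakest steps would be:
(i) the cyclodehydration that turns the opened butenolide A2 into the naphthalene of A3 – ring closure would hinge on the arylidene geometry and on attack para to one OBn group, in hot acid that endangers benzyl ethers;
(ii) the methanolysis–saponification pair on the way to A3 – two steps would be spent to make and remove a methyl ester before the real ester is formed;
(iii) the carbodiimide esterification of A3 with A4 – the most advanced intermediate would be committed to acylating a hindered, weakly nucleophilic α-hydroxy ester, with N-acylurea formation and base-promoted α-epimerisation as likely losses.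

**Plan of the new route**
Cuts: the two ring-fusion bonds C1–C8a and C4–C4a together (ring A leaves as a 4,5-dioxygenated benzyne), then C4–aryl, then the acyl–O bond to the lactate; the chain C1–C2(CO2R)–C3–C4 is never assembled but bought as coumalic acid.
Enabling feature: ring B carries H, CO2R, H, aryl on C1–C4, i.e. the C6/C5/C4/C3 pattern of a 3-aryl-2-oxo-2H-pyran-5-carboxylate, and ring A has identical oxygens on C6 and C7, so the aryne across C4a–C8a is symmetric and both orientations of addition give the same naphthalene.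
Ring order: ring B exists first as the pyranone, already esterified with the (R)-lactate; the pendant catechol ring is coupled to it; ring A is fused on last by [4+2] addition, and loss of CO2 aromatises ring B.
The weak steps cannot arise: no ring closure depends on alkene geometry or on the site of an electrophilic attack, the carboxyl is esterified only once (with the lactate, from two cheap components), and only hydrogenolysis follows the key step.

Key step: step 7

Assumption: coumalic acid, sodium (R)-danshensu, [3,4-bis(benzyloxy)phenyl]boronic acid and 3,4-bis(benzyloxy)phenol are taken as commercial; the (R) centre of natural danshensu is that of the target and is never a reaction site.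
Remark: the lactate half carries 4-methoxybenzyl (PMB) groups, which leave in the final hydrogenolysis together with the benzyl (Bn) groups and could also be removed by acid.
Notation: Lac* = (2R)-3-{3,4-bis[(4-methoxybenzyl)oxy]phenyl}-1-[(4-methoxybenzyl)oxy]-1-oxopropan-2-yl, the O-linked residue of the alcohol made in step 2. Naphthalene numbering: carboxyl on C2, aryl on C4, oxygens on C6 and C7.

**Route**

Step 1
Reactants: 1 coumalic acid (2-oxo-2H-pyran-5-carboxylic acid)
Product: 2 3-bromo-2-oxo-2H-pyran-5-carboxylic acid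
Conditions: Br2 (1.1 equiv), AcOH, 60 → 100 °C
Reagents that add atoms: bromine, BrBr
Why: Electrophilic bromination of a 2-pyranone by addition–elimination: C5 is blocked and deactivated by the carboxyl, so bromine should enter at C3 and HBr is lost on heating, while the un-ionised acid in AcOH disfavours ipso-bromodecarboxylation.

Step 2
Reactants: 3 sodium (2R)-3-(3,4-dihydroxyphenyl)-2-hydroxypropanoate (sodium danshensu)
Product: 4 4-methoxybenzyl (2R)-3-{3,4-bis[(4-methoxybenzyl)oxy]phenyl}-2-hydroxypropanoate
Conditions: PMBCl (3.3 equiv), K2CO3, Bu4NI (cat.), DMF, rt, Ar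
Reagents that add atoms: 4-methoxybenzyl chloride, COc1ccc(CCl)cc1
Why: Williamson O-alkylation in which carbonate ionises only the carboxylate and the two phenols, so the secondary alcohol stays free and the (R) centre is retained.

Step 3
Reactants: 2 3-bromo-2-oxo-2H-pyran-5-carboxylic acid; 4 4-methoxybenzyl (2R)-3-{3,4-bis[(4-methoxybenzyl)oxy]phenyl}-2-hydroxypropanoate
Product: 6 Lac* 3-bromo-2-oxo-2H-pyran-5-carboxylate, via 3-bromo-2-oxo-2H-pyran-5-carbonyl chloride 5 (not isolated)
Conditions: (COCl)2, DMF (cat.), CH2Cl2, 0 °C → rt, evaporate; then 4, 2,6-lutidine, CH2Cl2, −20 °C → rt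
Reagents that add atoms: none
Why: Acyl chloride formation and O-acylation of the secondary alcohol, which leaves the C–O bond at the stereocentre intact so that (R) is retained; the hindered weak base should neither add to the electrophilic pyranone C6 nor deprotonate the lactate α-carbon.

Step 4
Reactants: 6 Lac* 3-bromo-2-oxo-2H-pyran-5-carboxylate; 7 [3,4-bis(benzyloxy)phenyl]boronic acid
Product: 8 Lac* 3-[3,4-bis(benzyloxy)phenyl]-2-oxo-2H-pyran-5-carboxylate
Conditions: Pd(OAc)2 (3 mol %), SPhos (6 mol %), K3PO4, toluene–H2O (20:1), 40 °C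
Reagents that add atoms: none
Why: Suzuki–Miyaura coupling at the activated C3–Br bond of the 2-pyranone with an electron-rich arylboronic acid; a mild phosphate base and an active catalyst at low temperature should spare the pyranone ring and the lactate centre.

Step 5
Reactants: 9 3,4-bis(benzyloxy)phenol
Product: 10 2-bromo-4,5-bis(benzyloxy)phenol
Conditions: NBS (1.0 equiv), MeCN, −20 → 0 °C
Reagents that add atoms: N-bromosuccinimide, O=C1CCC(=O)N1Br
Why: Electrophilic aromatic bromination directed by the phenol: of its two ortho positions the unhindered one, which is also para to the 3-OBn group, should react, the other being flanked by two oxygen substituents.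

Step 6
Reactants: 10 2-bromo-4,5-bis(benzyloxy)phenol
Product: 13 4,5-bis(benzyloxy)-2-(trimethylsilyl)phenyl trifluoromethanesulfonate, via [2-bromo-4,5-bis(benzyloxy)phenoxy]trimethylsilane 11 (not isolated), via lithium 4,5-bis(benzyloxy)-2-(trimethylsilyl)phenolate 12 (not isolated)
Conditions: HMDS, THF, 70 °C, evaporate; n-BuLi, THF, −100 → −78 °C; Tf2O, −78 °C → rt
Reagents that add atoms: hexamethyldisilazane, C[Si](C)(C)N[Si](C)(C)C; trifluoromethanesulfonic anhydride, O=S(=O)(OS(=O)(=O)C(F)(F)F)C(F)(F)F
Why: Standard o-silylaryl triflate synthesis by O-silylation, bromine–lithium exchange, anionic 1,3-O→C silyl shift (retro-Brook rearrangement) and O-triflation; exchange at −100 °C should outrun benzylic deprotonation of the benzyl ethers.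

Step 7
Reactants: 8 Lac* 3-[3,4-bis(benzyloxy)phenyl]-2-oxo-2H-pyran-5-carboxylate; 13 4,5-bis(benzyloxy)-2-(trimethylsilyl)phenyl trifluoromethanesulfonate
Product: 16 Lac* 6,7-bis(benzyloxy)-4-[3,4-bis(benzyloxy)phenyl]naphthalene-2-carboxylate, via 4,5-bis(benzyloxy)benzyne 14 (not isolated), via Lac* 6,7-bis(benzyloxy)-4-[3,4-bis(benzyloxy)phenyl]-9-oxo-1,4-dihydro-1,4-(epoxymethano)naphthalene-2-carboxylate 15 (not isolated)
Conditions: 13 (1.5 equiv, slow addition), CsF (3 equiv), MeCN–toluene (1:1), rt → 50 °C
Reagents that add atoms: none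
Why: Fluoride attacks silicon of 13 and triflate leaves from the ortho carbon, giving the symmetric aryne 14, which adds as the 2π component across C3 and C6 of the 2-pyranone diene of 8 in a concerted [4+2] cycloaddition; the bridged lactone 15 (lactone O on C1, C=O on C4) then loses CO2 by retro-[4+2] cycloreversion. The closest known reaction type is the Diels–Alder/decarboxylation sequence of arynes with 2-pyranones such as coumalate esters, which gives 2-naphthoates. Ring B is closed as a carbocycle by intermolecular cycloaddition that forms C4–C4a and C1–C8a in one event (suprafacial on both partners, the diene being held s-cis by the lactone ring), and it is aromatised by extrusion of CO2 without oxidant or acid. No lasting stereocentre is formed: the two bridgehead centres of 15 arise as both epimers and are destroyed with the loss of CO2, while the (R)-lactate centre is not a reaction site and only meets weakly basic fluoride at 50 °C or below. The step needs site selectivity for the pyranone over the benzenoid rings of 8 and a single orientation of addition: the first is secured because only the pyranone offers a non-aromatic, s-cis-locked diene whose adduct aromatises irreversibly, and the second is made irrelevant by the C6/C7 symmetry of the aryne, so that aryl ends on C4 and the ester on C2 by construction.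

Step 8
Reactants: 16 Lac* 6,7-bis(benzyloxy)-4-[3,4-bis(benzyloxy)phenyl]naphthalene-2-carboxylate
Product: 17 eritrichin, (2R)-3-(3,4-dihydroxyphenyl)-2-{[4-(3,4-dihydroxyphenyl)-6,7-dihydroxynaphthalene-2-carbonyl]oxy}propanoic acid
Conditions: H2 (1 atm), 10% Pd/C, THF–MeOH, rt; filter under Ar
Reagents that add atoms: none
Why: Catalytic hydrogenolysis should cleave the four aryl benzyl ethers, the two aryl PMB ethers and the PMB ester, while the naphthalene and the secondary naphthoate ester (its O-bearing carbon is homobenzylic, not benzylic) are untouched, so the (R) centre is retained.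

**Compound list**

1 | coumalic acid (2-oxo-2H-pyran-5-carboxylic acid) | OC(=O)C1=COC(=O)C=C1 | starting material
2 | 3-bromo-2-oxo-2H-pyran-5-carboxylic acid | OC(=O)C1=COC(=O)C(Br)=C1 | intermediate
3 | sodium (2R)-3-(3,4-dihydroxyphenyl)-2-hydroxypropanoate | [Na+].[O-]C(=O)[C@H](O)Cc1ccc(O)c(O)c1 | starting material
4 | 4-methoxybenzyl (2R)-3-{3,4-bis[(4-methoxybenzyl)oxy]phenyl}-2-hydroxypropanoate | O[C@H](Cc1ccc(OCc2ccc(OC)cc2)c(OCc2ccc(OC)cc2)c1)C(=O)OCc1ccc(OC)cc1 | intermediate
5 | 3-bromo-2-oxo-2H-pyran-5-carbonyl chloride | ClC(=O)C1=COC(=O)C(Br)=C1 | intermediate (not isolated)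
6 | Lac* 3-bromo-2-oxo-2H-pyran-5-carboxylate | O=C(O[C@H](Cc1ccc(OCc2ccc(OC)cc2)c(OCc2ccc(OC)cc2)c1)C(=O)OCc1ccc(OC)cc1)C1=COC(=O)C(Br)=C1 | intermediate
7 | [3,4-bis(benzyloxy)phenyl]boronic acid | OB(O)c1ccc(OCc2ccccc2)c(OCc2ccccc2)c1 | starting material
8 | Lac* 3-[3,4-bis(benzyloxy)phenyl]-2-oxo-2H-pyran-5-carboxylate | O=C(O[C@H](Cc1ccc(OCc2ccc(OC)cc2)c(OCc2ccc(OC)cc2)c1)C(=O)OCc1ccc(OC)cc1)C1=COC(=O)C(c2ccc(OCc3ccccc3)c(OCc3ccccc3)c2)=C1 | intermediate
9 | 3,4-bis(benzyloxy)phenol | Oc1ccc(OCc2ccccc2)c(OCc2ccccc2)c1 | starting material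
10 | 2-bromo-4,5-bis(benzyloxy)phenol | Oc1cc(OCc2ccccc2)c(OCc2ccccc2)cc1Br | intermediate
11 | [2-bromo-4,5-bis(benzyloxy)phenoxy]trimethylsilane | C[Si](C)(C)Oc1cc(OCc2ccccc2)c(OCc2ccccc2)cc1Br | intermediate (not isolated)
12 | lithium 4,5-bis(benzyloxy)-2-(trimethylsilyl)phenolate | [Li+].[O-]c1cc(OCc2ccccc2)c(OCc2ccccc2)cc1[Si](C)(C)C | intermediate (not isolated)
13 | 4,5-bis(benzyloxy)-2-(trimethylsilyl)phenyl trifluoromethanesulfonate | C[Si](C)(C)c1cc(OCc2ccccc2)c(OCc2ccccc2)cc1OS(=O)(=O)C(F)(F)F | intermediate
14 | 4,5-bis(benzyloxy)benzyne (1,2-didehydro-4,5-bis(benzyloxy)benzene) | C1#CC=C(OCc2ccccc2)C(OCc2ccccc2)=C1 | intermediate (not isolated)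
15 | Lac* 6,7-bis(benzyloxy)-4-[3,4-bis(benzyloxy)phenyl]-9-oxo-1,4-dihydro-1,4-(epoxymethano)naphthalene-2-carboxylate (lactone O on C1, C=O on C4; both bridgehead epimers, bridgeheads left undefined) | O=C(O[C@H](Cc1ccc(OCc2ccc(OC)cc2)c(OCc2ccc(OC)cc2)c1)C(=O)OCc1ccc(OC)cc1)C1=CC2(c3ccc(OCc4ccccc4)c(OCc4ccccc4)c3)C(=O)OC1c1cc(OCc3ccccc3)c(OCc3ccccc3)cc12 | intermediate (not isolated)
16 | Lac* 6,7-bis(benzyloxy)-4-[3,4-bis(benzyloxy)phenyl]naphthalene-2-carboxylate | O=C(O[C@H](Cc1ccc(OCc2ccc(OC)cc2)c(OCc2ccc(OC)cc2)c1)C(=O)OCc1ccc(OC)cc1)c1cc(-c2ccc(OCc3ccccc3)c(OCc3ccccc3)c2)c2cc(OCc3ccccc3)c(OCc3ccccc3)cc2c1 | intermediate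
17 | eritrichin, (2R)-3-(3,4-dihydroxyphenyl)-2-{[4-(3,4-dihydroxyphenyl)-6,7-dihydroxynaphthalene-2-carbonyl]oxy}propanoic acid | O=C(O[C@H](Cc1ccc(O)c(O)c1)C(=O)O)c1cc(-c2ccc(O)c(O)c2)c2cc(O)c(O)cc2c1 | target

**Summary**

Total steps: 8.
Longest linear sequence: 5 steps (steps 2, 3, 4, 7, 8 from sodium danshensu; equally steps 1, 3, 4, 7, 8 from coumalic acid).

Steps most likely to fail:

1. Step 7. Cycloaddition at the aryl-substituted diene terminus may be slower than loss of the aryne to oligomerisation or fluoride adducts, and long contact with fluoride could erode the lactate centre. The fallback sets out from 6 and comes back at 16. The aryne 14 (from 13, CsF, MeCN–toluene) would be added to the less hindered bromopyranone 6, whose reacting diene terminus carries only a bromine atom in place of the bulky aryl group. This should give, via the bridged lactone Lac* 4-bromo-6,7-bis(benzyloxy)-9-oxo-1,4-dihydro-1,4-(epoxymethano)naphthalene-2-carboxylate F1 and loss of CO2, the bromonaphthoate Lac* 6,7-bis(benzyloxy)-4-bromonaphthalene-2-carboxylate F2. Suzuki–Miyaura coupling of F2 with 7 under the conditions of step 4 would then give 16.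

2. Step 4. Opening of the electrophilic pyranone ring by the basic medium, or base-mediated epimerisation or cleavage at the activated lactate ester, may compete with the coupling. The fallback sets out from 2 and comes back at 8. The free acid 2 would be coupled with 7 as its carboxylate (Pd(OAc)2, SPhos, K3PO4, dioxane–H2O, then acidification); the carboxylate is far less electrophilic than the ester and carries no stereocentre. This should give 3-[3,4-bis(benzyloxy)phenyl]-2-oxo-2H-pyran-5-carboxylic acid F3. Conversion with oxalyl chloride into 3-[3,4-bis(benzyloxy)phenyl]-2-oxo-2H-pyran-5-carbonyl chloride F4 and acylation of 4 with 2,6-lutidine, as in step 3, would give 8.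

3. Step 1. Ipso-bromodecarboxylation at C5 or over-bromination may take the place of clean substitution at C3. The fallback sets out from 1 and comes back at 2. Fischer esterification (MeOH, H2SO4) would give methyl 2-oxo-2H-pyran-5-carboxylate F5. Bromination of the ester (Br2, AcOH, heat), in which the masked carboxyl cannot be lost, would give methyl 3-bromo-2-oxo-2H-pyran-5-carboxylate F6. Acid hydrolysis (6 M HCl, dioxane, reflux), which the pyranone ring should tolerate, would give 2.

**Further compounds**

F1 | step 7 | Lac* 4-bromo-6,7-bis(benzyloxy)-9-oxo-1,4-dihydro-1,4-(epoxymethano)naphthalene-2-carboxylate (both bridgehead epimers) | O=C(O[C@H](Cc1ccc(OCc2ccc(OC)cc2)c(OCc2ccc(OC)cc2)c1)C(=O)OCc1ccc(OC)cc1)C1=CC2(Br)C(=O)OC1c1cc(OCc3ccccc3)c(OCc3ccccc3)cc12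
F2 | step 7 | Lac* 6,7-bis(benzyloxy)-4-bromonaphthalene-2-carboxylate | O=C(O[C@H](Cc1ccc(OCc2ccc(OC)cc2)c(OCc2ccc(OC)cc2)c1)C(=O)OCc1ccc(OC)cc1)c1cc(Br)c2cc(OCc3ccccc3)c(OCc3ccccc3)cc2c1
F3 | step 4 | 3-[3,4-bis(benzyloxy)phenyl]-2-oxo-2H-pyran-5-carboxylic acid | OC(=O)C1=COC(=O)C(c2ccc(OCc3ccccc3)c(OCc3ccccc3)c2)=C1
F4 | step 4 | 3-[3,4-bis(benzyloxy)phenyl]-2-oxo-2H-pyran-5-carbonyl chloride | ClC(=O)C1=COC(=O)C(c2ccc(OCc3ccccc3)c(OCc3ccccc3)c2)=C1
F5 | step 1 | methyl 2-oxo-2H-pyran-5-carboxylate | COC(=O)C1=COC(=O)C=C1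
F6 | step 1 | methyl 3-bromo-2-oxo-2H-pyran-5-carboxylate | COC(=O)C1=COC(=O)C(Br)=C1
A1 | direct plan | 4-[3,4-bis(benzyloxy)phenyl]-4-oxobutanoic acid | OC(=O)CCC(=O)c1ccc(OCc2ccccc2)c(OCc2ccccc2)c1
A2 | direct plan | (3E)-3-[3,4-bis(benzyloxy)benzylidene]-5-[3,4-bis(benzyloxy)phenyl]furan-2(3H)-one | O=C1OC(c2ccc(OCc3ccccc3)c(OCc3ccccc3)c2)=C/C1=C\c1ccc(OCc2ccccc2)c(OCc2ccccc2)c1
A3 | direct plan | 6,7-bis(benzyloxy)-4-[3,4-bis(benzyloxy)phenyl]naphthalene-2-carboxylic acid | OC(=O)c1cc(-c2ccc(OCc3ccccc3)c(OCc3ccccc3)c2)c2cc(OCc3ccccc3)c(OCc3ccccc3)cc2c1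
A4 | direct plan | benzyl (2R)-3-[3,4-bis(benzyloxy)phenyl]-2-hydroxypropanoate | O[C@H](Cc1ccc(OCc2ccccc2)c(OCc2ccccc2)c1)C(=O)OCc1ccccc1
A5 | direct plan | benzyl (2R)-3-[3,4-bis(benzyloxy)phenyl]-2-({6,7-bis(benzyloxy)-4-[3,4-bis(benzyloxy)phenyl]naphthalene-2-carbonyl}oxy)propanoate | O=C(O[C@H](Cc1ccc(OCc2ccccc2)c(OCc2ccccc2)c1)C(=O)OCc1ccccc1)c1cc(-c2ccc(OCc3ccccc3)c(OCc3ccccc3)c2)c2cc(OCc3ccccc3)c(OCc3ccccc3)cc2c1
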